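## The problem

Margaspidin (21) has no stereocentre, so the whole difficulty is regiochemical. Two hexasubstituted phloroglucinol rings are joined through one methylene carbon, from C5 of ring A to C1' of ring B. Each ring carries a butyryl group, a C-methyl group and three oxygens, and the rings differ in one point only: the oxygen para to the ketone is free on ring A (C4–OH) and methylated on ring B (C6'–OMe). A synthesis must therefore either tell six very similar phenolic oxygens apart or build the two rings differently from the start. The only handles for control are the two ketones, each flanked by two ortho oxygens and able to direct chelation-controlled chemistry to them. The free polyphenol is fragile: hydroxylated diarylmethanes of this kind exchange their halves in base (rottlerone change), can lose the bridge by ipso protonation in strong acid, and oxidise easily. The phenols should therefore be uncovered last and without base. The feature that opens the key step is the strict alternation on ring A: oxygen at C2, C4 and C6, carbon at C1 (butyryl), C3 (methyl) and C5 (bridge CH2). C2–C5 can thus come from a β-keto ester-derived 1-alkoxy-1,3-bis(silyloxy)diene, and C1/C6 from an alkyne bearing the acyl group and an alkoxy group.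

## Retrosynthesis

**21 from 20.** The last cut removes three O-alkyl bonds: the methyl groups on O2' and O4' of ring B and the ethyl group on O6 of ring A. All three ethers sit ortho to a ketone, whereas the methoxy group that must stay (C6') is para to the ring B ketone. Chelation-directed cleavage with BCl3 can therefore make the one distinction the target demands. Keeping three methyl ethers on ring B until this point lets the route start from a symmetric arene. Benzyl or other orthogonal groups would need an unsymmetrical starting material and a regioselective formylation.

**20 from 19 and 12.** The C3'–C(=O) bond of ring B is cut as a Friedel–Crafts acylation with butanoyl chloride 12. It is placed after ring A is complete because an enolisable aryl ketone would not survive the dianion and amide-base steps that prepare the diene. C3' is the only unsubstituted ring carbon in 19 and is activated by two ortho and one para methoxy groups, so position selectivity is not in question.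

**19 from 11 and 17.** Ring A is opened at C5–C6 and C1–C2. This (4+2) disconnection gives diene 11 (ring A C2–C5, with the methyl group and the ring B benzyl group attached) and push–pull ynone 17 (C1 with the butyryl group, C6 with the ethoxy group). Cutting at the bridge, a Friedel–Crafts union of two finished rings, would be shorter. It is kept in reserve only, because cross-coupling of two nearly identical nucleophilic rings is hard to control. The ring-forming cut fixes all six substituents of ring A by the polarity of two acyclic partners and makes ring A different from ring B by construction. The forward reaction must give head-to-tail orientation and aromatise cycloadduct 18 without losing the ethoxy group.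

**17 from 14 and 13, and 13 from 12.** The C(sp)–C(=O) bond of the ynone is cut to ethoxyacetylene 14 (through its lithium salt 15) and the N-methoxy-N-methylamide 13 of butanoic acid. The amide comes from butanoyl chloride 12. The amide route stops cleanly at the ketone stage through chelate 16, which an acid chloride would not do with a lithium acetylide.

**11 from 9 and 8.** The two O–Si bonds are cut in turn: diene 11 from silyl enol ether 9 through dienolate 10, and 9 from β-keto ester 8. This is the standard two-stage preparation of bis(silyloxy)dienes and asks only that the γ-CH2 of 9 be the sole acidic site, which it is.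

**8 from 7, 7 from 3 and 4, 3 from 1.** The bond between the benzylic carbon and the γ-carbon of the keto ester is cut as an aldol condensation of aldehyde 3 with dianion 5 of methyl 2-methyl-3-oxobutanoate 4. Aldol 6 is dehydrated to enone 7, and hydrogenation gives 8. Direct benzylation of the dianion would save a step, but benzylic halides of trialkoxybenzenes ionise and self-condense, whereas the aldehyde is stable. Aldehyde 3 comes from symmetric 2,4,6-trimethoxytoluene 1 through iminium salt 2. The two free positions of 1 are equivalent, so no regiochemical question arises.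

## Roads not taken

**Alternative 1:** Both rings would be cut at the bond between the butyryl-bearing carbon and an adjacent oxygenated carbon (C1–C6 and C3'–C2'). This leads to the open-chain bis(tetraketide) dimethyl 2,4-bis(2-methyl-3,5-dioxooctanoyl)pentanedioate A1. With Mg(OMe)2 in methanol each doubly activated methylene would attack its own ester carbonyl, and two Claisen closures followed by enolisation would give 1,1'-[methylenebis(2,4,6-trihydroxy-5-methylbenzene-3,1-diyl)]dibutan-1-one A2.
- Merits: both rings form in one operation, no protecting groups are needed, and the chemistry copies the biosynthesis. In ring-forming economy it is better than the chosen plan.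
- Weak points: A2 is the symmetric O-desmethyl compound. The target is its mono-methyl ether at one of two equivalent para oxygens, so the last step can only be statistical and must be run on a base-sensitive hexaphenol. A1 is a poly-β-carbonyl compound with several competing closure modes (aldol, pyrone formation), and its assembly is not short.
- Comparison: the chosen plan is longer in the ring-forming part and relies on a sensitive diene. Against this it sets two rings that are different from the moment ring A is made, so no statistical step is needed.

**Alternative 2:** All six aryl C–O bonds would be cut. The forward step is a sixfold copper-catalysed methoxylation (NaOMe, catalytic CuI, DMF–methanol) of bis(2,4,6-tribromo-3-methylphenyl)methane A3, giving bis(2,4,6-trimethoxy-3-methylphenyl)methane A4.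
- Merits: a symmetric series from cheap aromatics, no moisture-sensitive intermediates, and a bridge that is present from the start. In robustness of the individual operations it is at least equal to the chosen plan.
- Weak points: six substitutions at bromides that are each flanked by two ortho substituents invite incomplete exchange and protodebromination. After A4 two butyrylations are still needed. Chelation-controlled cleavage would then spare both para methoxy groups, one of which must still be removed from a symmetric compound. The desymmetrisation problem of alternative 1 returns, now as a demethylation.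
- Comparison: the chosen plan has an untested cycloaddition where this road has only known reactions. Against this it sets the fact that its para oxygen on ring A is never methylated.

**Alternative 3:** Ring A would be cut at C6–O and C1–C(=O). CsF would release the C1–C6 aryne from 2-{[2,4-bis(benzyloxy)-3-butanoyl-6-methoxy-5-methylphenyl]methyl}-3,5-bis(benzyloxy)-4-methyl-6-(trimethylsilyl)phenyl trifluoromethanesulfonate A5. Butanoic acid would add through oxygen at C6, and the C1 aryl anion would take over the acyl group, giving 2,4,2',4'-tetra-O-benzylmargaspidin A6. Hydrogenolysis would then give 21.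
- Merits: the end game is better than that of the chosen plan, because benzyl ethers are removed by hydrogenolysis, fully orthogonal to the methyl ether that must remain. The inductive effect of the C2 benzyloxy group also steers the nucleophile to C6, as required.
- Weak points: A5 is a hexasubstituted silyl triflate on an unsymmetrically protected bis-aryl skeleton, and every one of its substituents must be installed by stepwise aromatic substitution. The aryne is flanked on both sides, acyl transfer has to occur at a carbon between two substituents, and the ring B ketone and the benzyl ethers are exposed to fluoride and to the aryne.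
- Comparison: the chosen plan builds ring A with all its substituents from two acyclic pieces in one step. It pays for this with a less orthogonal final deprotection.

Key step: step 8

Remark (assumption on the chemistry): on acid work-up cycloadduct 18 is taken to lose methanol, not trimethylsilanol, so that C2 of ring A emerges as a free phenol, as in the known resorcinol-forming cases. If silanol were lost instead, the resulting C2 methyl ether would lie ortho to the ketone and be removed in step 10 all the same.

Remark (stereochemistry of intermediates): 9, 10 and 11 are expected as mixtures of double-bond isomers, and 4, 6, 7, 8, 16 and 18 as racemates or diastereomer mixtures. All these elements vanish on aromatisation, so only the E alkene of 7 is specified in the SMILES strings.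

## Steps

Step 1
Reactants: 1 2,4,6-trimethoxytoluene
Product: 3 2,4,6-trimethoxy-3-methylbenzaldehyde, via aryl iminium chloride 2 (not isolated)
Conditions: POCl3, DMF, 0 → 60 °C; then ice–water
Reagents that add atoms: N,N-dimethylformamide, CN(C)C=O; water, O
Why: Vilsmeier–Haack formylation of a trialkoxyarene; the two open positions of 1 are equivalent, the iminium group of 2 deactivates the ring against a second attack, and water converts 2 into the aldehyde.

Step 2
Reactants: 4 methyl 2-methyl-3-oxobutanoate; 3 2,4,6-trimethoxy-3-methylbenzaldehyde
Product: 7 methyl (4E)-2-methyl-3-oxo-5-(2,4,6-trimethoxy-3-methylphenyl)pent-4-enoate, via keto ester dianion 5 (not isolated), via aldol adduct 6 (not isolated)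
Conditions: LiN(iPr)2 (2.1 equiv), THF, −78 → 0 °C; 3, −78 → 0 °C; then 2 M HCl, 20 °C
Reagents that add atoms: none
Why: γ-Selective aldol addition of a β-keto ester dianion, which reacts at its terminal and more basic carbon; the benzylic hydroxyl of 6 should then leave under dilute acid, helped by the trimethoxyaryl group, to give the conjugated E enone (aldol condensation).

Step 3
Reactants: 7 methyl (4E)-2-methyl-3-oxo-5-(2,4,6-trimethoxy-3-methylphenyl)pent-4-enoate
Product: 8 methyl 2-methyl-3-oxo-5-(2,4,6-trimethoxy-3-methylphenyl)pentanoate
Conditions: H2 (1 atm), Pd/C, EtOAc, 20 °C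
Reagents that add atoms: none
Why: Heterogeneous catalytic hydrogenation of a conjugated C=C bond; the ketone, the ester and the aryl methyl ethers are inert under these conditions.

Step 4
Reactants: 8 methyl 2-methyl-3-oxo-5-(2,4,6-trimethoxy-3-methylphenyl)pentanoate
Product: 9 methyl 2-methyl-5-(2,4,6-trimethoxy-3-methylphenyl)-3-(trimethylsilyloxy)pent-2-enoate
Conditions: Me3SiCl, Et3N, toluene, 20 °C
Reagents that add atoms: chlorotrimethylsilane, C[Si](C)(C)Cl
Why: O-Silylation of an enolisable β-keto ester toward the doubly activated C2, the usual first stage of a bis(silyloxy)diene preparation; the enol ether geometry is of no consequence.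

Step 5
Reactants: 9 methyl 2-methyl-5-(2,4,6-trimethoxy-3-methylphenyl)-3-(trimethylsilyloxy)pent-2-enoate
Product: 11 1-methoxy-2-methyl-1,3-bis(trimethylsilyloxy)-5-(2,4,6-trimethoxy-3-methylphenyl)penta-1,3-diene, via lithium dienolate 10 (not isolated)
Conditions: LiN(iPr)2, THF, −78 °C; Me3SiCl, −78 → 20 °C; pentane, filtration under argon, used crude
Reagents that add atoms: chlorotrimethylsilane, C[Si](C)(C)Cl
Why: γ-Deprotonation of the silyloxy enoate (the C4 methylene is the only site that gives a conjugated ester dienolate) and O-silylation of 10; this is the standard second stage of bis(silyloxy)diene synthesis.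

Step 6
Reactants: 12 butanoyl chloride
Product: 13 N-methoxy-N-methylbutanamide
Conditions: MeNH(OMe)·HCl, Et3N (2.2 equiv), CH2Cl2, 0 → 20 °C
Reagents that add atoms: N,O-dimethylhydroxylamine hydrochloride, CNOC.Cl
Why: N-Acylation of an amine by an acid chloride, giving the amide needed for a controlled ketone synthesis.

Step 7
Reactants: 14 ethoxyacetylene; 13 N-methoxy-N-methylbutanamide
Product: 17 1-ethoxyhex-1-yn-3-one, via lithium ethoxyacetylide 15 (not isolated), via tetrahedral adduct 16 (not isolated)
Conditions: n-BuLi, THF, −78 °C; 13, −78 → −30 °C; inverse quench into cold 0.5 M HCl–Et2O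
Reagents that add atoms: none
Why: Weinreb ketone synthesis with a lithium acetylide; chelate 16 holds until the quench so that no second addition occurs, and the cold acidic quench protonates the released amine before it can add to the push–pull ynone.

Step 8
Reactants: 11 1-methoxy-2-methyl-1,3-bis(trimethylsilyloxy)-5-(2,4,6-trimethoxy-3-methylphenyl)penta-1,3-diene; 17 1-ethoxyhex-1-yn-3-one
Product: 19 1-{6-ethoxy-2,4-dihydroxy-3-methyl-5-[(2,4,6-trimethoxy-3-methylphenyl)methyl]phenyl}butan-1-one, via cyclohexadiene cycloadduct 18 (not isolated)
Conditions: 11 (1.5 equiv), toluene (about 1 M), −20 → 50 °C, argon; then 1 M HCl, THF, 20 °C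
Reagents that add atoms: none
Why: Proposed new method: the closest known reaction type is the Diels–Alder reaction and aromatisation of 1-alkoxy-1,3-bis(silyloxy)-1,3-dienes with alkynyl ketones and esters, which gives resorcinols; a 3-alkoxy ynone has not served as the two-carbon partner, and the reasoning is that its alkoxy-bearing carbon remains the electrophilic end of an alkynylogous ester, so the polarities of the partners stay matched. The diene terminus of 11 (ring A C5), its most nucleophilic carbon, should bond to the ethoxy-bearing carbon of 17 (C6) and the ketene acetal carbon (C2) to the acyl-bearing carbon (C1), either in one asynchronous concerted (4+2) event or as a Mukaiyama–Michael addition whose oxocarbenium/allenolate pair collapses by 6-exo-trig attack of the allenolate carbon on the oxocarbenium carbon; either way ring A closes as cyclohexa-1,4-diene 18. Dilute acid should then remove methanol from the mixed ketal carbon together with the C5 hydrogen (1,4-elimination) and hydrolyse both silyl ethers, so that all six substituents of ring A are in place in 19. No stereocentre is created that persists, since the two in 18 are destroyed on aromatisation. The selectivity needed is regiochemical (head-to-tail orientation) and chemoselective (ring C–C bond formation in preference to 1,2-addition at the ketone or loss of ethoxide); it rests on the push–pull polarisation of 17, on the absence of a Lewis acid that would favour carbonyl addition, and on temperatures below those at which ethyl ynol ethers fragment to ketenes.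

Step 9
Reactants: 19 1-{6-ethoxy-2,4-dihydroxy-3-methyl-5-[(2,4,6-trimethoxy-3-methylphenyl)methyl]phenyl}butan-1-one; 12 butanoyl chloride
Product: 20 1-{5-[(3-butanoyl-2,4,6-trimethoxy-5-methylphenyl)methyl]-6-ethoxy-2,4-dihydroxy-3-methylphenyl}butan-1-one
Conditions: TiCl4, CH2Cl2, −40 → 0 °C; then K2CO3, MeOH, 20 °C
Reagents that add atoms: none
Why: Friedel–Crafts acylation at C3' of ring B, the only unsubstituted ring carbon and one activated by three methoxy groups; ring A is deactivated by its ketone, mild methanolysis returns any phenolic butyrate to the phenol, and early loss of an ortho alkyl group would be harmless because the same ethers fall in step 10.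

Step 10
Reactants: 20 1-{5-[(3-butanoyl-2,4,6-trimethoxy-5-methylphenyl)methyl]-6-ethoxy-2,4-dihydroxy-3-methylphenyl}butan-1-one
Product: 21 margaspidin (1-{3-[(3-butanoyl-2,4,6-trihydroxy-5-methylphenyl)methyl]-2,6-dihydroxy-4-methoxy-5-methylphenyl}butan-1-one)
Conditions: BCl3 (excess), CH2Cl2, −78 → 20 °C; then ice–water
Reagents that add atoms: none
Why: Chelation-directed ether cleavage: BCl3 bridges a ketone oxygen and an ortho ether oxygen and chloride removes the alkyl group by SN2, which applies to the C2' and C4' methyl ethers and the C6 ethyl ether but not to the C6' methoxy group para to the ring B ketone; the non-basic work-up spares the bridge.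

## Compound list

1 | 2,4,6-trimethoxytoluene | COc1cc(OC)c(C)c(OC)c1 | starting material
2 | N-methyl-N-[(2,4,6-trimethoxy-3-methylphenyl)methylidene]methanaminium chloride | C[N+](C)=Cc1c(OC)c(C)c(OC)cc1OC.[Cl-] | intermediate
3 | 2,4,6-trimethoxy-3-methylbenzaldehyde | O=Cc1c(OC)c(C)c(OC)cc1OC | intermediate
4 | methyl 2-methyl-3-oxobutanoate (racemic) | CC(=O)C(C)C(=O)OC | starting material
5 | dilithium 1-methoxy-2-methylbuta-1,3-diene-1,3-bis(olate) | [Li+].[Li+].C=C([O-])C(C)=C([O-])OC | intermediate
6 | methyl 5-hydroxy-2-methyl-3-oxo-5-(2,4,6-trimethoxy-3-methylphenyl)pentanoate (diastereomer mixture) | COC(=O)C(C)C(=O)CC(O)c1c(OC)c(C)c(OC)cc1OC | intermediate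
7 | methyl (4E)-2-methyl-3-oxo-5-(2,4,6-trimethoxy-3-methylphenyl)pent-4-enoate (racemic) | COC(=O)C(C)C(=O)/C=C/c1c(OC)c(C)c(OC)cc1OC | intermediate
8 | methyl 2-methyl-3-oxo-5-(2,4,6-trimethoxy-3-methylphenyl)pentanoate (racemic) | COC(=O)C(C)C(=O)CCc1c(OC)c(C)c(OC)cc1OC | intermediate
9 | methyl 2-methyl-5-(2,4,6-trimethoxy-3-methylphenyl)-3-(trimethylsilyloxy)pent-2-enoate (E/Z mixture) | COC(=O)C(C)=C(O[Si](C)(C)C)CCc1c(OC)c(C)c(OC)cc1OC | intermediate
10 | lithium 1-methoxy-2-methyl-5-(2,4,6-trimethoxy-3-methylphenyl)-3-(trimethylsilyloxy)penta-1,3-dien-1-olate | [Li+].COC([O-])=C(C)C(O[Si](C)(C)C)=CCc1c(OC)c(C)c(OC)cc1OC | intermediate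
11 | 1-methoxy-2-methyl-1,3-bis(trimethylsilyloxy)-5-(2,4,6-trimethoxy-3-methylphenyl)penta-1,3-diene (mixture of geometric isomers) | COC(O[Si](C)(C)C)=C(C)C(O[Si](C)(C)C)=CCc1c(OC)c(C)c(OC)cc1OC | intermediate
12 | butanoyl chloride | CCCC(=O)Cl | starting material
13 | N-methoxy-N-methylbutanamide | CCCC(=O)N(C)OC | intermediate
14 | ethoxyacetylene | CCOC#C | starting material
15 | lithium ethoxyacetylide | [Li+].[C-]#COCC | intermediate
16 | lithium 1-ethoxy-3-[methoxy(methyl)amino]hex-1-yn-3-olate (racemic) | [Li+].CCCC([O-])(C#COCC)N(C)OC | intermediate
17 | 1-ethoxyhex-1-yn-3-one | CCCC(=O)C#COCC | intermediate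
18 | 1-{2-ethoxy-6-methoxy-5-methyl-3-[(2,4,6-trimethoxy-3-methylphenyl)methyl]-4,6-bis(trimethylsilyloxy)cyclohexa-1,4-dien-1-yl}butan-1-one (diastereomer mixture) | CCCC(=O)C1=C(OCC)C(Cc2c(OC)cc(OC)c(C)c2OC)C(O[Si](C)(C)C)=C(C)C1(OC)O[Si](C)(C)C | intermediate
19 | 1-{6-ethoxy-2,4-dihydroxy-3-methyl-5-[(2,4,6-trimethoxy-3-methylphenyl)methyl]phenyl}butan-1-one | CCCC(=O)c1c(O)c(C)c(O)c(Cc2c(OC)cc(OC)c(C)c2OC)c1OCC | intermediate
20 | 1-{5-[(3-butanoyl-2,4,6-trimethoxy-5-methylphenyl)methyl]-6-ethoxy-2,4-dihydroxy-3-methylphenyl}butan-1-one | CCCC(=O)c1c(O)c(C)c(O)c(Cc2c(OC)c(C(=O)CCC)c(OC)c(C)c2OC)c1OCC | intermediate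
21 | margaspidin | CCCC(=O)c1c(O)c(C)c(O)c(Cc2c(O)c(C(=O)CCC)c(O)c(C)c2OC)c1O | target

## Step count and risk

Total step count: 10. Longest linear sequence: 8 (steps 1–5, 8, 9, 10); the ynone branch (steps 6, 7) joins at step 8.

**Step 8 (key step).** The cycloaddition may be too slow, because the ethoxy group donates into the ynone and both bond-forming carbons are substituted; the diene would then be lost by hydrolysis. Alternatively, the first C–C bond may form and ethoxide be expelled (addition–elimination) instead of ring closure. The fallback uses known chemistry, sets out from 1 and 12 and rejoins the route at 21: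
- Commercial 2-methylbenzene-1,3,5-triol is C-acylated with 12 (AlCl3) to 1-(2,4,6-trihydroxy-3-methylphenyl)butan-1-one F1.
- A Mannich reaction (formaldehyde, dimethylamine) at its only free ring position gives 1-{3-[(dimethylamino)methyl]-2,4,6-trihydroxy-5-methylphenyl}butan-1-one F2.
- Heating F2 with an excess of 1 in dioxane releases the ortho-quinone methide, which alkylates the electron-rich arene to 1-{2,4,6-trihydroxy-3-methyl-5-[(2,4,6-trimethoxy-3-methylphenyl)methyl]phenyl}butan-1-one F3.
- Butyrylation of ring B as in step 9 gives 1-{3-[(3-butanoyl-2,4,6-trimethoxy-5-methylphenyl)methyl]-2,4,6-trihydroxy-5-methylphenyl}butan-1-one F4, and BCl3 as in step 10 gives 21.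

**Step 10.** Cleavage may stop short or go too far. The second ortho ether on each ketone reacts more slowly once the first boron chelate has tied up the carbonyl, and ethyl leaves more slowly than methyl. The C6' methoxy group, twisted out of plane by two ortho substituents, is also more Lewis basic than an ordinary anisole. The fallback sets out from 20: BBr3 removes all alkyl groups to give 1,1'-[methylenebis(2,4,6-trihydroxy-5-methylbenzene-3,1-diyl)]dibutan-1-one F5 (the same compound as A2). One equivalent of diazomethane, with no base present, then methylates a para hydroxyl, the most acidic and the only non-chelated type. F5 is symmetric, so either para oxygen gives 21, at the cost of a statistical mono/bis distribution.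

**Step 9.** O-Acylation of the ring A hydroxyls may compete, and the Lewis acid may induce ipso attack at the bridge carbon with loss of the benzyl unit. The fallback sets out from 19 and returns at 20:
- Acetylation (Ac2O, pyridine, DMAP) gives 4-butanoyl-5-ethoxy-2-methyl-6-[(2,4,6-trimethoxy-3-methylphenyl)methyl]-1,3-phenylene diacetate F6, in which ring A is capped and further deactivated.
- Friedel–Crafts butyrylation with 12 gives 4-butanoyl-6-[(3-butanoyl-2,4,6-trimethoxy-5-methylphenyl)methyl]-5-ethoxy-2-methyl-1,3-phenylene diacetate F7.
- K2CO3 in methanol removes the acetates to give 20.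

**Step 2.** The doubly ortho-substituted, weakly electrophilic aldehyde may convert poorly or revert by retro-aldol, and the benzylic cation may alkylate another arene during the acid dehydration. The fallback sets out from 3 and returns at 8:
- Doebner condensation with malonic acid (pyridine, piperidine) gives (2E)-3-(2,4,6-trimethoxy-3-methylphenyl)prop-2-enoic acid F8.
- Hydrogenation (H2, Pd/C) gives 3-(2,4,6-trimethoxy-3-methylphenyl)propanoic acid F9.
- Carbonyldiimidazole gives 1-(1H-imidazol-1-yl)-3-(2,4,6-trimethoxy-3-methylphenyl)propan-1-one F10.
- Acylation of the magnesium enolate of methyl hydrogen methylmalonate (MgCl2, Et3N) with F10, followed by decarboxylation, gives 8.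

**Step 7.** The liberated N,O-dimethylhydroxylamine or water may add to the push–pull ynone during work-up. The fallback sets out from 14 and returns at 17: acetylide 15 is added to butanal to give 1-ethoxyhex-1-yn-3-ol F11, which is oxidised with MnO2 under neutral conditions to 17.

## Further compounds

F1 | step 8 | 1-(2,4,6-trihydroxy-3-methylphenyl)butan-1-one | CCCC(=O)c1c(O)c(C)c(O)cc1O
F2 | step 8 | 1-{3-[(dimethylamino)methyl]-2,4,6-trihydroxy-5-methylphenyl}butan-1-one | CCCC(=O)c1c(O)c(C)c(O)c(CN(C)C)c1O
F3 | step 8 | 1-{2,4,6-trihydroxy-3-methyl-5-[(2,4,6-trimethoxy-3-methylphenyl)methyl]phenyl}butan-1-one | CCCC(=O)c1c(O)c(C)c(O)c(Cc2c(OC)cc(OC)c(C)c2OC)c1O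
F4 | step 8 | 1-{3-[(3-butanoyl-2,4,6-trimethoxy-5-methylphenyl)methyl]-2,4,6-trihydroxy-5-methylphenyl}butan-1-one | CCCC(=O)c1c(O)c(C)c(O)c(Cc2c(OC)c(C(=O)CCC)c(OC)c(C)c2OC)c1O
F5 | step 10 | 1,1'-[methylenebis(2,4,6-trihydroxy-5-methylbenzene-3,1-diyl)]dibutan-1-one | CCCC(=O)c1c(O)c(C)c(O)c(Cc2c(O)c(C)c(O)c(C(=O)CCC)c2O)c1O
F6 | step 9 | 4-butanoyl-5-ethoxy-2-methyl-6-[(2,4,6-trimethoxy-3-methylphenyl)methyl]-1,3-phenylene diacetate | CCCC(=O)c1c(OC(C)=O)c(C)c(OC(C)=O)c(Cc2c(OC)cc(OC)c(C)c2OC)c1OCC
F7 | step 9 | 4-butanoyl-6-[(3-butanoyl-2,4,6-trimethoxy-5-methylphenyl)methyl]-5-ethoxy-2-methyl-1,3-phenylene diacetate | CCCC(=O)c1c(OC(C)=O)c(C)c(OC(C)=O)c(Cc2c(OC)c(C(=O)CCC)c(OC)c(C)c2OC)c1OCC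
F8 | step 2 | (2E)-3-(2,4,6-trimethoxy-3-methylphenyl)prop-2-enoic acid | OC(=O)/C=C/c1c(OC)c(C)c(OC)cc1OC
F9 | step 2 | 3-(2,4,6-trimethoxy-3-methylphenyl)propanoic acid | OC(=O)CCc1c(OC)c(C)c(OC)cc1OC
F10 | step 2 | 1-(1H-imidazol-1-yl)-3-(2,4,6-trimethoxy-3-methylphenyl)propan-1-one | O=C(CCc1c(OC)c(C)c(OC)cc1OC)n1ccnc1
F11 | step 7 | 1-ethoxyhex-1-yn-3-ol (racemic) | CCCC(O)C#COCC
A1 | alternative 1 | dimethyl 2,4-bis(2-methyl-3,5-dioxooctanoyl)pentanedioate (mixture of stereoisomers) | COC(=O)C(CC(C(=O)OC)C(=O)C(C)C(=O)CC(=O)CCC)C(=O)C(C)C(=O)CC(=O)CCC
A2 | alternative 1 | 1,1'-[methylenebis(2,4,6-trihydroxy-5-methylbenzene-3,1-diyl)]dibutan-1-one | CCCC(=O)c1c(O)c(C)c(O)c(Cc2c(O)c(C)c(O)c(C(=O)CCC)c2O)c1O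
A3 | alternative 2 | bis(2,4,6-tribromo-3-methylphenyl)methane | Cc1c(Br)cc(Br)c(Cc2c(Br)cc(Br)c(C)c2Br)c1Br
A4 | alternative 2 | bis(2,4,6-trimethoxy-3-methylphenyl)methane | COc1cc(OC)c(Cc2c(OC)cc(OC)c(C)c2OC)c(OC)c1C
A5 | alternative 3 | 2-{[2,4-bis(benzyloxy)-3-butanoyl-6-methoxy-5-methylphenyl]methyl}-3,5-bis(benzyloxy)-4-methyl-6-(trimethylsilyl)phenyl trifluoromethanesulfonate | C[Si](C)(C)c1c(OCc2ccccc2)c(C)c(OCc2ccccc2)c(Cc2c(OCc3ccccc3)c(C(=O)CCC)c(OCc3ccccc3)c(C)c2OC)c1OS(=O)(=O)C(F)(F)F
A6 | alternative 3 | 2,4,2',4'-tetra-O-benzylmargaspidin | CCCC(=O)c1c(OCc2ccccc2)c(C)c(OCc2ccccc2)c(Cc2c(OCc3ccccc3)c(C(=O)CCC)c(OCc3ccccc3)c(C)c2OC)c1O
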